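The route rests on cutting the C1–C2 bond of the chalcan unit, between the diarylmethine carbon C1 and the carbinol carbon C2. C1 sits between C6 of the catechin A ring (flanked by O5 and O7) and the para-oxygenated catechol B ring, so its chloride ionises to a planar, highly stabilised benzhydryl cation. C2 is made the α-carbon of a ketone on the upper phloroglucinol A ring. In the key step a chiral ammonium enolate of this α-benzyloxy ketone captures the cation: both halves are joined, C2 is set by the catalyst, C1 by the transition-state topicity, and both C1 epimers of the electrophile converge. The extra carbonyl oxygen leaves in the final hydrogenolysis.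

Key step: step 7

Remark (abbreviation): in names, "BrCat" is the (2R,3S)-3,5,7-tris(benzyloxy)-2-[3,4-bis(benzyloxy)phenyl]-8-bromochroman-6-yl group, i.e. 8-bromo-penta-O-benzyl-(+)-catechin-6-yl.

Remark (assumption): the facial sense known for cinchona-ammonium glycolate alkylation of α-alkoxy aryl ketones (cinchonidinium salts give 2S) is taken to hold for ketone 12, so the pseudo-enantiomeric cinchoninium salt is used to reach 2R in 14.

Step 1
Reactants: 1 (+)-catechin
Product: 2 5,7,3',4'-tetra-O-benzyl-(+)-catechin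
Conditions: BnBr (4.4 equiv), K2CO3, DMF, 0 °C to rt
Reagents that add atoms: benzyl bromide, BrCc1ccccc1
Why: Williamson ether synthesis in which carbonate alkylates the four phenols but not the secondary 3-OH, leaving the chiral-pool centres C2 and C3 untouched.

Step 2
Reactants: 2 5,7,3',4'-tetra-O-benzyl-(+)-catechin
Product: 3 3,5,7,3',4'-penta-O-benzyl-(+)-catechin
Conditions: NaH, BnBr, DMF, 0 °C to rt
Reagents that add atoms: benzyl bromide, BrCc1ccccc1
Why: Williamson etherification of the secondary alcohol with NaH, safe for C2 because no free 4'-phenol remains to open the pyran ring through a quinone methide.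

Step 3
Reactants: 3 3,5,7,3',4'-penta-O-benzyl-(+)-catechin
Product: 4 8-bromo-3,5,7,3',4'-penta-O-benzyl-(+)-catechin
Conditions: NBS (1.0 equiv), CH2Cl2, −78 to 0 °C
Reagents that add atoms: N-bromosuccinimide, O=C1CCC(=O)N1Br
Why: Electrophilic aromatic bromination goes to C8, the more reactive A-ring position of 5,7-di-O-alkyl flavans, so bromine blocks C8 and leaves C6 as the only free nucleophilic carbon.

Step 4
Reactants: 4 8-bromo-3,5,7,3',4'-penta-O-benzyl-(+)-catechin
Product: 5 8-bromo-6-formyl-3,5,7,3',4'-penta-O-benzyl-(+)-catechin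
Conditions: POCl3, DMF, 1,2-dichloroethane, 70 °C; then H2O
Reagents that add atoms: N,N-dimethylformamide, CN(C)C=O; water, O
Why: Vilsmeier–Haack formylation at C6, the only unsubstituted carbon of the trioxygenated A ring.

Step 5
Reactants: 5 8-bromo-6-formyl-3,5,7,3',4'-penta-O-benzyl-(+)-catechin; 6 4-bromo-1,2-bis(benzyloxy)benzene
Product: 8 [3,4-bis(benzyloxy)phenyl](BrCat)methanol (both carbinol epimers), via 3,4-bis(benzyloxy)phenylmagnesium bromide 7 (not isolated)
Conditions: 6, Mg, THF, rt; then 5, THF, −20 to 0 °C; aq. NH4Cl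
Reagents that add atoms: none
Why: Grignard addition to the aldehyde; the new carbinol centre (future C1) should form as an epimer mixture, which does not matter because this carbon is planarised in step 7.

Step 6
Reactants: 9 1,3,5-tris(benzyloxy)benzene; 10 2-(benzyloxy)-N-methoxy-N-methylacetamide
Product: 12 2-(benzyloxy)-1-[2,4,6-tris(benzyloxy)phenyl]ethan-1-one, via 2,4,6-tris(benzyloxy)phenyllithium 11 (not isolated)
Conditions: n-BuLi, THF, 0 °C; then 10, −78 to 0 °C; aq. NH4Cl
Reagents that add atoms: none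
Why: Directed ortho-lithiation between two benzyloxy groups followed by Weinreb ketone synthesis, whose chelated tetrahedral intermediate prevents over-addition.

Step 7
Reactants: 8 [3,4-bis(benzyloxy)phenyl](BrCat)methanol (both carbinol epimers); 12 2-(benzyloxy)-1-[2,4,6-tris(benzyloxy)phenyl]ethan-1-one
Product: 14 (2R,3R)-2-(benzyloxy)-3-[3,4-bis(benzyloxy)phenyl]-3-(BrCat)-1-[2,4,6-tris(benzyloxy)phenyl]propan-1-one, via diarylmethyl chloride 13 (not isolated)
Conditions: 8, SOCl2, CH2Cl2, 0 °C, evaporate; then 12 (1.5 equiv), O-allyl-N-(2,3,4-trifluorobenzyl)cinchoninium bromide (10 mol %), CsOH·H2O, 4 Å MS, toluene–CH2Cl2, −40 °C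
Reagents that add atoms: none
Why: The chlorides 13 ionise readily because C1 is flanked by the 2,4,6-trioxygenated catechin A ring and the para-oxygenated B ring, so both epimers should react through one planar, ion-paired benzhydryl cation that is captured at carbon by the caesium/ammonium (Z)-enolate of 12 (SN1-like C-alkylation under solid–liquid phase transfer). The closest known reaction types are the cinchona-ammonium-catalysed asymmetric glycolate alkylation of α-alkoxy aryl ketones and the phase-transfer benzhydrylation of glycine-imine enolates. No ring is closed. C2 (R here, S in the target once the carbonyl carbon has become CH2) is set by the cinchoninium cation, which shields one face of the enolate. C1 (R) should follow from an open transition state in which the bulky, twisted A-ring aryl lies anti to the enolate carbon, the flat B-ring aryl sits next to the small C2–H, and C1–H sits next to the benzyloxy group. The step needs C- over O-alkylation and capture of 13 faster than its hydrolysis, which the soft ion-paired enolate, the low temperature, the sieves and the excess of 12 are meant to secure.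

Step 8
Reactants: 14 (2R,3R)-2-(benzyloxy)-3-[3,4-bis(benzyloxy)phenyl]-3-(BrCat)-1-[2,4,6-tris(benzyloxy)phenyl]propan-1-one
Product: 15 (1RS,2R,3R)-2-(benzyloxy)-3-[3,4-bis(benzyloxy)phenyl]-3-(BrCat)-1-[2,4,6-tris(benzyloxy)phenyl]propan-1-ol
Conditions: NaBH4, THF–MeOH, 0 °C to rt
Reagents that add atoms: none
Why: Borohydride reduction of the aryl ketone; the new benzylic carbinol centre forms without control and is removed in step 9, while C2 and C1 are not touched.

Step 9
Reactants: 15 (1RS,2R,3R)-2-(benzyloxy)-3-[3,4-bis(benzyloxy)phenyl]-3-(BrCat)-1-[2,4,6-tris(benzyloxy)phenyl]propan-1-ol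
Product: 16 (2R,3S)-2-(3,4-dihydroxyphenyl)-6-[(1R,2S)-1-(3,4-dihydroxyphenyl)-2-hydroxy-3-(2,4,6-trihydroxyphenyl)propyl]chromane-3,5,7-triol (the target chalcan–flavan dimer)
Conditions: H2 (1 atm), 20% Pd(OH)2/C, THF–MeOH, rt
Reagents that add atoms: none
Why: Catalytic hydrogenolysis should cleave the eleven benzyl ethers and the C8–Br bond and reduce the ortho,para-oxygenated benzylic C–OH to CH2 (as in the reduction of flavan-3,4-diols to flavan-3-ols), while the non-benzylic C2 carbinol and the C1 methine keep their configuration.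

Compound list
1 | (+)-catechin, (2R,3S)-2-(3,4-dihydroxyphenyl)chromane-3,5,7-triol | O[C@H]1Cc2c(O)cc(O)cc2O[C@@H]1c1ccc(O)c(O)c1 | starting material
2 | 5,7,3',4'-tetra-O-benzyl-(+)-catechin | O[C@H]1Cc2c(OCc3ccccc3)cc(OCc3ccccc3)cc2O[C@@H]1c1ccc(OCc2ccccc2)c(OCc2ccccc2)c1 | intermediate
3 | 3,5,7,3',4'-penta-O-benzyl-(+)-catechin | c1ccccc1CO[C@H]1Cc2c(OCc3ccccc3)cc(OCc3ccccc3)cc2O[C@@H]1c1ccc(OCc2ccccc2)c(OCc2ccccc2)c1 | intermediate
4 | 8-bromo-3,5,7,3',4'-penta-O-benzyl-(+)-catechin | c1ccccc1CO[C@H]1Cc2c(OCc3ccccc3)cc(OCc3ccccc3)c(Br)c2O[C@@H]1c1ccc(OCc2ccccc2)c(OCc2ccccc2)c1 | intermediate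
5 | 8-bromo-6-formyl-3,5,7,3',4'-penta-O-benzyl-(+)-catechin | c1ccccc1CO[C@H]1Cc2c(OCc3ccccc3)c(C=O)c(OCc3ccccc3)c(Br)c2O[C@@H]1c1ccc(OCc2ccccc2)c(OCc2ccccc2)c1 | intermediate
6 | 4-bromo-1,2-bis(benzyloxy)benzene | Brc1ccc(OCc2ccccc2)c(OCc2ccccc2)c1 | starting material
7 | 3,4-bis(benzyloxy)phenylmagnesium bromide (not isolated) | Br[Mg]c1ccc(OCc2ccccc2)c(OCc2ccccc2)c1 | intermediate
8 | [3,4-bis(benzyloxy)phenyl](BrCat)methanol, both carbinol epimers | c1ccccc1CO[C@H]1Cc2c(OCc3ccccc3)c(C(O)c3ccc(OCc4ccccc4)c(OCc4ccccc4)c3)c(OCc3ccccc3)c(Br)c2O[C@@H]1c1ccc(OCc2ccccc2)c(OCc2ccccc2)c1 | intermediate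
9 | 1,3,5-tris(benzyloxy)benzene | c1ccccc1COc1cc(OCc2ccccc2)cc(OCc2ccccc2)c1 | starting material
10 | 2-(benzyloxy)-N-methoxy-N-methylacetamide | CON(C)C(=O)COCc1ccccc1 | starting material
11 | 2,4,6-tris(benzyloxy)phenyllithium (not isolated) | [Li]c1c(OCc2ccccc2)cc(OCc2ccccc2)cc1OCc1ccccc1 | intermediate
12 | 2-(benzyloxy)-1-[2,4,6-tris(benzyloxy)phenyl]ethan-1-one | O=C(COCc1ccccc1)c1c(OCc2ccccc2)cc(OCc2ccccc2)cc1OCc1ccccc1 | intermediate
13 | chloro[3,4-bis(benzyloxy)phenyl](BrCat)methane, both epimers (not isolated) | c1ccccc1CO[C@H]1Cc2c(OCc3ccccc3)c(C(Cl)c3ccc(OCc4ccccc4)c(OCc4ccccc4)c3)c(OCc3ccccc3)c(Br)c2O[C@@H]1c1ccc(OCc2ccccc2)c(OCc2ccccc2)c1 | intermediate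
14 | (2R,3R)-2-(benzyloxy)-3-[3,4-bis(benzyloxy)phenyl]-3-(BrCat)-1-[2,4,6-tris(benzyloxy)phenyl]propan-1-one | O=C(c1c(OCc2ccccc2)cc(OCc2ccccc2)cc1OCc1ccccc1)[C@H](OCc1ccccc1)[C@H](c1ccc(OCc2ccccc2)c(OCc2ccccc2)c1)c1c(OCc2ccccc2)c(Br)c2c(c1OCc1ccccc1)C[C@H](OCc1ccccc1)[C@@H](c1ccc(OCc3ccccc3)c(OCc3ccccc3)c1)O2 | intermediate
15 | (1RS,2R,3R)-2-(benzyloxy)-3-[3,4-bis(benzyloxy)phenyl]-3-(BrCat)-1-[2,4,6-tris(benzyloxy)phenyl]propan-1-ol | OC(c1c(OCc2ccccc2)cc(OCc2ccccc2)cc1OCc1ccccc1)[C@H](OCc1ccccc1)[C@H](c1ccc(OCc2ccccc2)c(OCc2ccccc2)c1)c1c(OCc2ccccc2)c(Br)c2c(c1OCc1ccccc1)C[C@H](OCc1ccccc1)[C@@H](c1ccc(OCc3ccccc3)c(OCc3ccccc3)c1)O2 | intermediate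
16 | the target chalcan–flavan dimer, (2R,3S)-2-(3,4-dihydroxyphenyl)-6-[(1R,2S)-1-(3,4-dihydroxyphenyl)-2-hydroxy-3-(2,4,6-trihydroxyphenyl)propyl]chromane-3,5,7-triol | Oc1cc(O)c(C[C@H](O)[C@H](c2ccc(O)c(O)c2)c2c(O)cc3c(c2O)C[C@H](O)[C@@H](c2ccc(O)c(O)c2)O3)c(O)c1 | target

Total step count: 9. Longest linear sequence: 8 (steps 1, 2, 3, 4, 5, 7, 8, 9).

Steps most likely to fail

Step 7. The ion-pair alkylation may show poor facial control at C2 or C1, the enolate may be O-alkylated, or the electrophile may be hydrolysed by the hydroxide base before the C–C bond forms. The fallback sets out from 8 and returns at 15, and moves the bond formation to acidic enamine catalysis. Carbinol 8, benzyloxyacetaldehyde and (2S,5S)-5-benzyl-2-tert-butyl-3-methylimidazolidin-4-one trifluoroacetate (20 mol %) in Et2O at 0 °C should ionise the carbinol in situ and alkylate the chiral enamine (organocatalytic SN1-type α-alkylation of an aldehyde with a benzhydryl alcohol). This catalyst antipode is chosen from the usual enamine-shielding model. The product would be (2R,3R)-2-(benzyloxy)-3-[3,4-bis(benzyloxy)phenyl]-3-(BrCat)propanal F1. Addition of this aldehyde at −78 °C to aryllithium 11 (made from 9 as in step 6) would give alcohol 15.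

Step 9. The benzylic C–O hydrogenolysis may stall once the phenols are free, or the transient ortho-quinone methide may be trapped by a neighbouring phenol to close a chroman ring. The fallback sets out from 15 and returns at 16, and removes the benzylic oxygen by a radical path before deprotection (Barton–McCombie deoxygenation). NaH, CS2 and MeI in THF would give O-[(1RS,2R,3R)-2-(benzyloxy)-3-[3,4-bis(benzyloxy)phenyl]-3-(BrCat)-1-[2,4,6-tris(benzyloxy)phenyl]propyl] S-methyl dithiocarbonate F2. Bu3SnH (1.1 equiv) with Et3B/air in toluene at rt would then give (2S,3R)-2-(benzyloxy)-3-[3,4-bis(benzyloxy)phenyl]-3-(BrCat)-1-[2,4,6-tris(benzyloxy)phenyl]propane F3. Should the stannane also reduce part of the C8–Br bond, nothing is lost, because that bromine is removed in the hydrogenolysis in any case. Hydrogenolysis of this compound (H2, Pd(OH)2/C) would give 16.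

Step 4. Electrophilic substitution at the hindered, bromine-deactivated C6 may be sluggish, or ipso attack may displace the bromine. The fallback sets out from 4 and returns at 8, and replaces formylation plus Grignard addition by acylation plus reduction. 3,4-Bis(benzyloxy)benzoic acid and TFAA in CH2Cl2 would give 3,4-bis(benzyloxy)benzoic trifluoroacetic anhydride F4. With cat. H3PO4 this mixed anhydride should acylate 4 at C6 (Friedel–Crafts acylation) to give [3,4-bis(benzyloxy)phenyl](BrCat)methanone F5. Reduction with LiBH4 in THF would give carbinol 8.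

Further compounds
F1 | step 7 | (2R,3R)-2-(benzyloxy)-3-[3,4-bis(benzyloxy)phenyl]-3-(BrCat)propanal | O=C[C@H](OCc1ccccc1)[C@H](c1ccc(OCc2ccccc2)c(OCc2ccccc2)c1)c1c(OCc2ccccc2)c(Br)c2c(c1OCc1ccccc1)C[C@H](OCc1ccccc1)[C@@H](c1ccc(OCc3ccccc3)c(OCc3ccccc3)c1)O2
F2 | step 9 | O-[(1RS,2R,3R)-2-(benzyloxy)-3-[3,4-bis(benzyloxy)phenyl]-3-(BrCat)-1-[2,4,6-tris(benzyloxy)phenyl]propyl] S-methyl dithiocarbonate | CSC(=S)OC(c1c(OCc2ccccc2)cc(OCc2ccccc2)cc1OCc1ccccc1)[C@H](OCc1ccccc1)[C@H](c1ccc(OCc2ccccc2)c(OCc2ccccc2)c1)c1c(OCc2ccccc2)c(Br)c2c(c1OCc1ccccc1)C[C@H](OCc1ccccc1)[C@@H](c1ccc(OCc3ccccc3)c(OCc3ccccc3)c1)O2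
F3 | step 9 | (2S,3R)-2-(benzyloxy)-3-[3,4-bis(benzyloxy)phenyl]-3-(BrCat)-1-[2,4,6-tris(benzyloxy)phenyl]propane | C(c1c(OCc2ccccc2)cc(OCc2ccccc2)cc1OCc1ccccc1)[C@H](OCc1ccccc1)[C@H](c1ccc(OCc2ccccc2)c(OCc2ccccc2)c1)c1c(OCc2ccccc2)c(Br)c2c(c1OCc1ccccc1)C[C@H](OCc1ccccc1)[C@@H](c1ccc(OCc3ccccc3)c(OCc3ccccc3)c1)O2
F4 | step 4 | 3,4-bis(benzyloxy)benzoic trifluoroacetic anhydride | O=C(OC(=O)C(F)(F)F)c1ccc(OCc2ccccc2)c(OCc2ccccc2)c1
F5 | step 4 | [3,4-bis(benzyloxy)phenyl](BrCat)methanone | c1ccccc1CO[C@H]1Cc2c(OCc3ccccc3)c(C(=O)c3ccc(OCc4ccccc4)c(OCc4ccccc4)c3)c(OCc3ccccc3)c(Br)c2O[C@@H]1c1ccc(OCc2ccccc2)c(OCc2ccccc2)c1
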